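**Plan**

Ring A is numbered C1 (OMe), C2 (H), C3 (2-phenylethyl), C4 (OMe), C5 (OMe), C6 (3-hydroxy-3-methylbutyl); ring B is the unsubstituted phenyl.
Retrosynthesis: the C4–O bond is cut first. This leaves an arene with a mirror plane through C3 and C6, whose C2–H and C4–H are identical and each para to a methoxy group.
Further cuts: the tertiary C–O bond (hydration of a prenyl group), the C6–CH2 bond (aryllithium between the two methoxy groups plus prenyl bromide) and the C=C of the later ethylene bridge (Wittig).
Forward: Wittig olefination and hydrogenation give the bibenzyl, C6 is prenylated and the alkene hydrated. Anodic methoxylation then takes the symmetric arene to the C1,C4 quinone bisketal, and hydrolysis, reduction and double O-methylation restore ring A as the 1,4,5-trimethoxy arene.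
No ring is formed at any stage, and the target is achiral, so no stereocentre has to be set.

Key step: step 5

Remark: the first two-electron product of the electrolysis has the constitution of the target itself. It is oxidised more easily than its precursor 10 and cannot be collected there, so it carries one number (12), as the transient of step 5 and as the product of step 8.
Remark: alkene 4 is expected as a mixture of E and Z isomers and organomercurial 9 is racemic. Both elements disappear in the following operation, so their SMILES carry no descriptors.

**Route**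

Step 1
Reactants: 1 3,5-dimethoxybenzaldehyde; 2 benzyltriphenylphosphonium chloride
Product: 4 1,3-dimethoxy-5-(2-phenylethenyl)benzene (E/Z mixture), via benzylidenetriphenylphosphorane 3 (not isolated)
Conditions: KOt-Bu, THF, 0 °C to rt
Reagents that add atoms: benzyltriphenylphosphonium chloride 2, [Cl-].c1ccc(C[P+](c2ccccc2)(c2ccccc2)c2ccccc2)cc1
Why: Wittig olefination of a non-enolisable aryl aldehyde with the semi-stabilised benzyl ylide should be clean, and the alkene geometry is irrelevant because the double bond is saturated in the next step.

Step 2
Reactants: 4 1,3-dimethoxy-5-(2-phenylethenyl)benzene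
Product: 5 1,3-dimethoxy-5-(2-phenylethyl)benzene
Conditions: H2 (1 atm), 10% Pd/C, EtOAc, rt
Reagents that add atoms: none
Why: Heterogeneous catalytic hydrogenation saturates the stilbene double bond of both isomers, while aryl methyl ethers and the benzene rings are inert at atmospheric pressure.

Step 3
Reactants: 5 1,3-dimethoxy-5-(2-phenylethyl)benzene; 6 1-bromo-3-methylbut-2-ene
Product: 8 1,3-dimethoxy-2-(3-methylbut-2-en-1-yl)-5-(2-phenylethyl)benzene, via aryllithium 7 (not isolated)
Conditions: n-BuLi, THF, 0 °C to rt; then 6, 0 °C to rt
Reagents that add atoms: 1-bromo-3-methylbut-2-ene 6, CC(C)=CCBr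
Why: Directed ortho-metalation removes the C6 proton flanked by both methoxy groups, and the aryllithium should displace the primary allylic bromide in an SN2 alkylation, as is usual for 2-lithiated resorcinol dimethyl ethers.

Step 4
Reactants: 8 1,3-dimethoxy-2-(3-methylbut-2-en-1-yl)-5-(2-phenylethyl)benzene
Product: 10 4-[2,6-dimethoxy-4-(2-phenylethyl)phenyl]-2-methylbutan-2-ol, via organomercurial acetate 9 (not isolated)
Conditions: Hg(OAc)2, THF/H2O (1:1), rt; then 3 M aq. NaOH, NaBH4, 0 °C
Reagents that add atoms: water, O
Why: Oxymercuration–demercuration is a Markovnikov hydration in which water opens the mercurinium ion at the tertiary carbon without rearrangement and NaBH4 replaces mercury by hydrogen, which would also return any ring-mercurated material to the arene.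

Step 5
Reactants: 10 4-[2,6-dimethoxy-4-(2-phenylethyl)phenyl]-2-methylbutan-2-ol; 11 methanol
Product: 13 2-methyl-4-[2,3,3,6,6-pentamethoxy-4-(2-phenylethyl)cyclohexa-1,4-dien-1-yl]butan-2-ol, via trimethoxyarene 12 (not isolated)
Conditions: undivided cell, Pt gauze anode, Pt cathode, constant current, 1% KOH in MeOH, 0 °C, until 10 is consumed (4 F/mol in theory)
Reagents that add atoms: methanol 11, CO
Why: Anodic nuclear methoxylation of methoxyarenes in methanolic KOH, carried through to the quinone bisketal, is an established reaction class to which 1,3-dimethoxyarenes belong. Ring A of 10 should be oxidised at platinum to its radical cation, methoxide should add at C4 (para to the C1 methoxy, ortho to the C5 methoxy), and a second electron transfer with loss of the C4 proton gives the 1,2,4-trioxygenated arene 12. Each added methoxy group lowers the oxidation potential, so 12 is oxidised in preference to 10 and takes up two more methoxides at C1 and C4, giving the base-stable C1,C4 bisketal 13 in which C5 keeps its methoxy group as an enol ether. No ring closes and no stereocentre arises. The step needs attack at an unsubstituted carbon of ring A and not at a benzylic CH2 or in ring B: the mirror plane through C3 and C6 makes C2 and C4 identical, the methoxide medium favours nuclear over side-chain substitution, and the unsubstituted phenyl ring is oxidised only at much higher potential. If the tertiary hydroxyl competed with methoxide at C1, the resulting cyclic mixed ketal would still converge on the same quinone in step 6.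

Step 6
Reactants: 13 2-methyl-4-[2,3,3,6,6-pentamethoxy-4-(2-phenylethyl)cyclohexa-1,4-dien-1-yl]butan-2-ol
Product: 15 2-(3-hydroxy-3-methylbutyl)-3-methoxy-5-(2-phenylethyl)cyclohexa-2,5-diene-1,4-dione, via quinone monoketal 14 (not isolated)
Conditions: 1 M aq. HCl, THF, 0 °C to rt
Reagents that add atoms: water, O
Why: Acid-catalysed ketal hydrolysis should remove the C1 ketal first, because its oxocarbenium ion is stabilised through C6=C5 by the C5 methoxy group, and then the C4 ketal, while the C5 methoxy group survives as a vinylogous ester and the tertiary alcohol tolerates dilute acid at room temperature.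

Step 7
Reactants: 15 2-(3-hydroxy-3-methylbutyl)-3-methoxy-5-(2-phenylethyl)cyclohexa-2,5-diene-1,4-dione
Product: 16 2-(3-hydroxy-3-methylbutyl)-3-methoxy-5-(2-phenylethyl)benzene-1,4-diol
Conditions: Na2S2O4, THF/H2O, rt, argon
Reagents that add atoms: none
Why: Quinone reduction with Na2S2O4 is the standard two-electron conversion of a para-benzoquinone into its hydroquinone and touches neither the tertiary alcohol nor the methoxy group nor ring B.

Step 8
Reactants: 16 2-(3-hydroxy-3-methylbutyl)-3-methoxy-5-(2-phenylethyl)benzene-1,4-diol
Product: 12 2-methyl-4-[2,3,6-trimethoxy-4-(2-phenylethyl)phenyl]butan-2-ol (the target)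
Conditions: MeI, K2CO3, acetone, reflux, argon
Reagents that add atoms: iodomethane, CI
Why: Williamson ether synthesis, in which K2CO3 deprotonates only the two phenols and MeI methylates them by SN2, while the far less acidic tertiary alcohol stays free.

**Compound list**

1 | 3,5-dimethoxybenzaldehyde | COc1cc(C=O)cc(OC)c1 | starting material
2 | benzyltriphenylphosphonium chloride | [Cl-].c1ccc(C[P+](c2ccccc2)(c2ccccc2)c2ccccc2)cc1 | starting material
3 | benzylidenetriphenylphosphorane | c1ccc(C=P(c2ccccc2)(c2ccccc2)c2ccccc2)cc1 | intermediate
4 | 1,3-dimethoxy-5-(2-phenylethenyl)benzene (E/Z mixture) | COc1cc(C=Cc2ccccc2)cc(OC)c1 | intermediate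
5 | 1,3-dimethoxy-5-(2-phenylethyl)benzene | COc1cc(CCc2ccccc2)cc(OC)c1 | intermediate
6 | 1-bromo-3-methylbut-2-ene | CC(C)=CCBr | starting material
7 | [2,6-dimethoxy-4-(2-phenylethyl)phenyl]lithium | [Li]c1c(OC)cc(CCc2ccccc2)cc1OC | intermediate
8 | 1,3-dimethoxy-2-(3-methylbut-2-en-1-yl)-5-(2-phenylethyl)benzene | COc1cc(CCc2ccccc2)cc(OC)c1CC=C(C)C | intermediate
9 | (acetato){1-[2,6-dimethoxy-4-(2-phenylethyl)phenyl]-3-hydroxy-3-methylbutan-2-yl}mercury (racemic) | CC(=O)O[Hg]C(Cc1c(OC)cc(CCc2ccccc2)cc1OC)C(C)(C)O | intermediate
10 | 4-[2,6-dimethoxy-4-(2-phenylethyl)phenyl]-2-methylbutan-2-ol | COc1cc(CCc2ccccc2)cc(OC)c1CCC(C)(C)O | intermediate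
11 | methanol | CO | starting material
12 | 2-methyl-4-[2,3,6-trimethoxy-4-(2-phenylethyl)phenyl]butan-2-ol | COc1cc(CCc2ccccc2)c(OC)c(OC)c1CCC(C)(C)O | target (also the transient of step 5)
13 | 2-methyl-4-[2,3,3,6,6-pentamethoxy-4-(2-phenylethyl)cyclohexa-1,4-dien-1-yl]butan-2-ol | COC1=C(CCC(C)(C)O)C(OC)(OC)C=C(CCc2ccccc2)C1(OC)OC | intermediate
14 | 2-(3-hydroxy-3-methylbutyl)-3,4,4-trimethoxy-5-(2-phenylethyl)cyclohexa-2,5-dien-1-one | COC1=C(CCC(C)(C)O)C(=O)C=C(CCc2ccccc2)C1(OC)OC | intermediate
15 | 2-(3-hydroxy-3-methylbutyl)-3-methoxy-5-(2-phenylethyl)cyclohexa-2,5-diene-1,4-dione | COC1=C(CCC(C)(C)O)C(=O)C=C(CCc2ccccc2)C1=O | intermediate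
16 | 2-(3-hydroxy-3-methylbutyl)-3-methoxy-5-(2-phenylethyl)benzene-1,4-diol | COc1c(O)c(CCc2ccccc2)cc(O)c1CCC(C)(C)O | intermediate

**Count and risks**

Total step count: 8. Longest linear sequence: 8 steps (from 1 to 12).

Steps most likely to fail:

Step 5. The anode may fail to deliver site-controlled, complete oxidation: methoxylation at a benzylic CH2, fouling of the electrode, or over-oxidation of the electron-rich product could keep the arene from going cleanly to the bisketal. In that case the C4–O bond would be made by halogenation and copper-mediated substitution. The fallback sets out from 10. NBS in MeCN at 0 °C should brominate once at the only kind of free position on ring A to give 4-[3-bromo-2,6-dimethoxy-4-(2-phenylethyl)phenyl]-2-methylbutan-2-ol F1. Ullmann-type methoxylation of this bromide (NaOMe, CuBr, DMF/MeOH, 110 °C) should then give 12 directly, so the route is rejoined at 12 and steps 6 to 8 fall away.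

Step 6. Hydrolysis may stall after the first ketal, and the stronger acid needed for the second may ionise the tertiary alcohol, leading to dehydration or ring closure onto ring A. The fallback sets out from 13 and avoids the quinone altogether. Dilute aqueous AcOH in acetone at 0 °C should stop at the vinylogous-ester monoketal 14, which is then isolated. Reductive aromatisation of 14 with Zn dust in AcOH/THF, a known reaction of quinone monoketals that expels one methanol, should give 2-(3-hydroxy-3-methylbutyl)-3,4-dimethoxy-5-(2-phenylethyl)phenol F2. Methylation of this single phenol (MeI, K2CO3, acetone) rejoins the route at 12.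

Step 3. The aryllithium may act as a base toward the allylic bromide, attack it with allylic transposition or undergo halogen–metal exchange, so that alkylation is incomplete and the product is hard to free from recovered 5. The fallback sets out from 5 and replaces the alkylation by a cross-coupling. The same aryllithium 7 is quenched with I2 to give 2-iodo-1,3-dimethoxy-5-(2-phenylethyl)benzene F3, which can be purified. Sonogashira coupling with 2-methylbut-3-yn-2-ol (PdCl2(PPh3)2, CuI, Et3N, 60 °C) should give 4-[2,6-dimethoxy-4-(2-phenylethyl)phenyl]-2-methylbut-3-yn-2-ol F4. Hydrogenation of the alkyne (H2, 10% Pd/C, EtOAc) rejoins the route at 10, which also makes the hydration of step 4 unnecessary.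

**Further compounds**

F1 | step 5 | 4-[3-bromo-2,6-dimethoxy-4-(2-phenylethyl)phenyl]-2-methylbutan-2-ol | COc1cc(CCc2ccccc2)c(Br)c(OC)c1CCC(C)(C)O
F2 | step 6 | 2-(3-hydroxy-3-methylbutyl)-3,4-dimethoxy-5-(2-phenylethyl)phenol | COc1c(OC)c(CCc2ccccc2)cc(O)c1CCC(C)(C)O
F3 | step 3 | 2-iodo-1,3-dimethoxy-5-(2-phenylethyl)benzene | COc1cc(CCc2ccccc2)cc(OC)c1I
F4 | step 3 | 4-[2,6-dimethoxy-4-(2-phenylethyl)phenyl]-2-methylbut-3-yn-2-ol | COc1cc(CCc2ccccc2)cc(OC)c1C#CC(C)(C)O
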